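**Remarks on the chemistry**
- Numbering: C7 is the benzylic carbinol carbon, C8 the carbon bearing the aryloxy oxygen, C9 the methyl group. Ring A is the 3,4,5-trimethoxyphenyl ring (C1 on C7). Ring B is the 2,6-dimethoxyphenoxy ring (C4' bears the ether oxygen, C1' the chain C7'=C8'–C9'). In the propan-1-ol names C1 = C7 and C2 = C8.
- Configuration check: the target's descriptors were derived from its structure as (7R,8R), the threo (syn) series. Chelation-controlled aryl addition to an (R)-2-aryloxypropanal leads to this isomer, and one inversion of an (S)-lactate supplies the (R) centre. No structure needed correcting.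
- Compounds 1 and 2 are assumed to be bought as catalogue items.

## Structural features

The target is an acyclic 8-O-4' neolignan in which no ring has to be built. Ring A is bonded through C1 to the chain C7–C8–C9, and the oxygen on C8 is the phenolic oxygen at C4' of ring B, which carries an (E)-3-hydroxyprop-1-enyl chain at C1'. C7, a secondary benzylic carbinol, and C8, which bears the aryloxy oxygen and the C9 methyl group, are adjacent stereocentres, both R, in the threo relationship. Three groups are fragile: the C7 benzylic alcohol, which ionises easily under acid because of the para-methoxy group of ring A; the cinnamyl-type allylic alcohol of ring B with its E-alkene; and, in any carbonyl precursor, the C8 hydrogen, which is acidified by the carbonyl and the aryloxy group together. The skeleton is simple; the real difficulty is to control two contiguous stereocentres on an open chain, one of them attached to a hindered and weakly basic di-ortho-substituted aryloxy group, without loss of configuration at C8. The feature used by the key step is that C7 is bonded only to ring A C1, its hydroxyl and C8, while C8 has the substituent pattern of lactic acid. C8 can therefore come from the chiral pool, and C7 can be created by adding the ring A aryl group to a C7 aldehyde whose carbonyl oxygen and C8 ether oxygen sit in a five-membered magnesium chelate, with the ortho-methoxy oxygens of ring B as further donors.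

## Logic of the disconnections

**10 to 9.** The first cut is not in the skeleton: the O–H bond of the C9' hydroxyl in 10 is replaced by an O–Si bond to give 9. A free allylic alcohol would consume the organomagnesium reagent of the preceding step and place a second alkoxide near the chelate. Nothing is gained in simplicity, but the carbon–carbon bond formation becomes possible. The forward cleavage must not be acidic, because the C7 carbinol and the cinnamyl alcohol both ionise under acid; fluoride meets this.

**9 to 7 and 8.** 9 is cut at the C1–C7 bond. This is the only carbon–carbon bond between ring A and the chain, and cutting it separates an achiral nucleophile (7) from an electrophile (8) that already holds C8, ring B and the whole protected side chain. The gain is full convergence, and C7 appears in the same step as the last skeletal bond. The forward step must deliver the aryl group to one face of the carbonyl under control of C8 and must not enolise 8.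

**8 to 5.** 8 is traced back to 5 by raising C7 from the aldehyde to the ester oxidation level. An α-aryloxy aldehyde does not keep its configuration on storage or on silica, whereas the ester does, so the aldehyde should exist only between two cold operations. The forward step must stop at the aldehyde and must not be basic.

**7 to 6.** The C–Mg bond of 7 is replaced by the C–Br bond of 6. The forward step is a magnesium insertion and sets no selectivity problem.

**5 to 3 and 4.** 5 is cut at the C8–O bond on the alkyl side, not at O–C4'. Ring B is electron-rich and can only act as the nucleophile, and C8 then has exactly the substitution of a lactate ester, which is available as a single enantiomer. The stereocentre is bought, and ring B with its chain becomes an achiral phenol. The forward step must be a clean SN2 inversion at a secondary carbon by a hindered phenol under neutral conditions, so 4 must have the S configuration.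

**3 to 1 and 2.** 3 is cut at the C1'–C7' bond between ring B and the propenyl chain. Both pieces are commercial, and the chain arrives complete, E-configured and already silylated. This shortens the route to the aldehyde precursor relative to an olefination, reduction and silylation sequence from an aromatic aldehyde, and it avoids a free phenolic allylic diol and a phenol-versus-alcohol selective silylation. The forward coupling has to tolerate the free phenol and keep the alkene geometry.

## Other disconnections considered

**Alternative 1:** The cut is the C7–C8 bond. In the forward direction (S)-4-benzyl-3-[2-(4-bromo-2,6-dimethoxyphenoxy)acetyl]oxazolidin-2-one A1 is enolised with Bu2BOTf and iPr2NEt (Z geometry) and added to 3,4,5-trimethoxybenzaldehyde A2. A closed chair transition state should give the syn aldol (S)-4-benzyl-3-[(2S,3R)-2-(4-bromo-2,6-dimethoxyphenoxy)-3-hydroxy-3-(3,4,5-trimethoxyphenyl)propanoyl]oxazolidin-2-one A3.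
- In its favour: both stereocentres are created together under auxiliary control that does not depend on the donor ability of an aryloxy oxygen, and no configurationally labile α-aryloxy aldehyde is handled. On the predictability of the stereochemical outcome this plan is the better of the two.
- Against it here: A3 has C9 at the carboxylic oxidation level and a bromine where the side chain belongs. C9 must be taken down to a methyl group (reductive removal of the auxiliary, selective activation of the primary hydroxyl next to the benzylic one, hydride displacement), and the 1,3-relationship invites oxetane formation or retro-aldol cleavage. The propenol chain must then be coupled on with 2 and unmasked.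
- Comparison: structurally, the chosen plan buys C8 with its methyl group already in place. Mechanistically, a closed boron transition state is more dependable than an open-chain magnesium chelate. In step economy the alternative needs about ten operations, including the preparation of A1, and consumes a stoichiometric auxiliary, against six steps.

**Alternative 2:** The cut is the O–C4' bond on the aryl side. In the forward direction (1R,2R)-1-(methoxymethoxy)-1-(3,4,5-trimethoxyphenyl)propan-2-ol A4 is deprotonated with KN(SiMe3)2 and attacks the fluorine-bearing carbon of 4-fluoro-3,5-dimethoxybenzaldehyde A5. Loss of fluoride from the Meisenheimer adduct would give 4-{[(1R,2R)-1-(methoxymethoxy)-1-(3,4,5-trimethoxyphenyl)propan-2-yl]oxy}-3,5-dimethoxybenzaldehyde A6.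
- In its favour: both stereocentres would come from a reagent-controlled asymmetric dihydroxylation of an E-alkene, which fixes the threo relationship by construction. The key step touches no stereocentre, and C8 is never α to a carbonyl. On the configurational safety of C8 and on the origin of the relative configuration this plan is the better one, and in convergence it is the equal of the chosen plan.
- Against it here: the ipso carbon is flanked by two methoxy groups that crowd it and donate into the ring, and it is activated by a single para formyl group. The nucleophile is a hindered secondary alkoxide that can instead add to the aldehyde or trigger acetal migration. The two secondary hydroxyls must be told apart before the key step. The acetal must be removed with acid at the end, in the presence of an ionisable benzylic position and a cinnamyl alcohol. A6 still needs a two-carbon homologation and a reduction.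
- Comparison: in the chosen plan ring B reacts as a nucleophile, its natural polarity, while here it must be an electrophile. The alternative would need about eight steps against six.

**Alternative 3:** No skeletal bond is cut; the C8–H and C9–H bonds are removed to give a C8=C9 enol ether. In the forward direction (R)-2-(4-bromo-2,6-dimethoxyphenoxy)-1-(3,4,5-trimethoxyphenyl)prop-2-en-1-ol A7 is hydrogenated with [Rh(nbd)(dppb)]BF4 under H2. The cationic monovalent rhodium binds the C7 hydroxyl and the alkene, and hydrogen is delivered to the face fixed by minimised allylic strain. This would give (1R,2R)-2-(4-bromo-2,6-dimethoxyphenoxy)-1-(3,4,5-trimethoxyphenyl)propan-1-ol A8.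
- In its favour: the step is catalytic and atom-economical. A hydroxyl group binds rhodium far better than an aryloxy oxygen binds magnesium, so on the certainty of diastereoselection this step is the equal of, or better than, the chosen key step. C8 is created late and is never α to a carbonyl.
- Against it here: C7 must first be made as a single enantiomer by a separate asymmetric carbonyl reduction, so two independent stereo-defining steps are needed. A7 is at once an allylic and benzylic alcohol and an enol ether, and is therefore very acid-labile. The alkene is electron-rich, and its oxygen substituent may compete for the metal. Hydrogenolysis of the aryl C–Br or benzylic C–O bond is possible. The cinnamyl alkene cannot be present during hydrogenation, so the side chain must be attached afterwards with 2 and then desilylated.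
- Comparison: the step count is about equal (six). The chosen plan has a single stereo-defining event after a chiral-pool start and carries the complete ring B chain through, at the price of relying on weak chelation.

Key step: step 5

## Route

Step 1
Reactants: 1 4-bromo-2,6-dimethoxyphenol; 2 (E)-tert-butyldimethyl{[3-(4,4,5,5-tetramethyl-1,3,2-dioxaborolan-2-yl)prop-2-en-1-yl]oxy}silane
Product: 3 4-[(E)-3-(tert-butyldimethylsilyloxy)prop-1-enyl]-2,6-dimethoxyphenol
Conditions: 2 (1.2 equiv), Pd(OAc)2 (2 mol%), SPhos (4 mol%), K3PO4 (3 equiv), THF/H2O 10:1, degassed, 60 °C; aq. NH4Cl work-up
Reagents that add atoms: none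
Why: Suzuki–Miyaura cross-coupling: zerovalent palladium carrying the electron-rich dialkylbiarylphosphine inserts into the C–Br bond even of the phenoxide form of 1, transmetalation from the E-alkenylboronate retains the alkene geometry, and reductive elimination forms the C1'–C7' bond. The primary silyl ether and the phenol (carried as its phenoxide, hence the third equivalent of base) should not be affected by aqueous phosphate at this temperature.

Step 2
Reactants: 3 4-[(E)-3-(tert-butyldimethylsilyloxy)prop-1-enyl]-2,6-dimethoxyphenol; 4 ethyl (S)-lactate (ethyl (2S)-2-hydroxypropanoate)
Product: 5 ethyl (R)-2-{4-[(E)-3-(tert-butyldimethylsilyloxy)prop-1-enyl]-2,6-dimethoxyphenoxy}propanoate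
Conditions: 4 (1.3 equiv), PPh3 (1.4 equiv), DIAD (1.4 equiv, added dropwise), THF, 0 °C → rt
Reagents that add atoms: none
Why: Mitsunobu etherification: the hydroxyl of 4 is activated as an alkoxyphosphonium ion and displaced by the phenoxide of 3 (pKa near 10) in an SN2 reaction that the adjacent ester accelerates, so the carbon is inverted and (S) becomes the (R) configuration needed at C8. The medium is essentially neutral, so neither the new α-aryloxy ester centre nor the silyl ether is at risk.

Step 3
Reactants: 6 5-bromo-1,2,3-trimethoxybenzene
Product: 7 3,4,5-trimethoxyphenylmagnesium bromide (about 1 M in THF, titrated, used as the solution)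
Conditions: Mg turnings (1.3 equiv), I2 (cat.), THF, 45–60 °C
Reagents that add atoms: magnesium, [Mg]
Why: Grignard reagent formation by insertion of magnesium into the aryl C–Br bond, routine for alkoxy-substituted aryl bromides in THF; the solution is kept concentrated so that little THF enters step 5.

Step 4
Reactants: 5 ethyl (R)-2-{4-[(E)-3-(tert-butyldimethylsilyloxy)prop-1-enyl]-2,6-dimethoxyphenoxy}propanoate
Product: 8 (R)-2-{4-[(E)-3-(tert-butyldimethylsilyloxy)prop-1-enyl]-2,6-dimethoxyphenoxy}propanal
Conditions: iBu2AlH (1.15 equiv), CH2Cl2, −78 °C; MeOH at −78 °C, then cold aq. potassium sodium tartrate (KNaC4H4O6); concentrated below 20 °C, not chromatographed, used at once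
Reagents that add atoms: none
Why: Partial reduction of an ester with iBu2AlH: at −78 °C the tetrahedral aluminium hemiacetal, stabilised by coordination to the C8 oxygen, should not collapse before the quench, so the aldehyde is not reduced further. No base is present and the aldehyde is handled cold and briefly, which should keep C8 intact.

Step 5
Reactants: 8 (R)-2-{4-[(E)-3-(tert-butyldimethylsilyloxy)prop-1-enyl]-2,6-dimethoxyphenoxy}propanal; 7 3,4,5-trimethoxyphenylmagnesium bromide
Product: 9 (1R,2R)-2-{4-[(E)-3-(tert-butyldimethylsilyloxy)prop-1-enyl]-2,6-dimethoxyphenoxy}-1-(3,4,5-trimethoxyphenyl)propan-1-ol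
Conditions: MgBr2·OEt2 (2.5 equiv), CH2Cl2, −78 °C, 30 min; then 7 (1.5 equiv, about 1 M in THF) added slowly, −78 °C; sat. aq. NH4Cl at −78 °C
Reagents that add atoms: none
Why: This is a chelation-controlled 1,2-addition of an aryl Grignard reagent to an α-alkoxy aldehyde (Cram chelate model); the closest known reaction type is the MgBr2-mediated addition of organomagnesium reagents to O-protected lactaldehydes, and no ring is closed. MgBr2·OEt2 in the non-coordinating solvent binds the carbonyl oxygen and the C8 ether oxygen before the nucleophile is present, which fixes the C7=O and C8–O bonds syn-periplanar in a five-membered chelate; an ortho-methoxy oxygen of ring B can occupy a further site on magnesium and offsets the low basicity of the aryloxy oxygen. In this chelate the C8 hydrogen lies on one face of the carbonyl and the C9 methyl group on the other, and the aryl group of 7 is delivered along the Bürgi–Dunitz trajectory past the hydrogen, that is to the Re face of the (R)-aldehyde, forming the C1–C7 bond. The new stereocentre C7 is thereby set as R by substrate control from C8, which is the 7,8-threo (1R,2R) carbinol, whereas the open Felkin–Anh transition state would lead to the erythro isomer. The step needs facial selectivity at the carbonyl and addition in preference to enolisation: the first is secured by the two oxygen donors of the substrate together with pre-complexation, a small THF fraction and low temperature, the second by the low basicity of an aryl Grignard reagent at −78 °C. The silyl ether, the alkene and the aryl ethers are inert here, and the cold NH4Cl quench avoids acid at the new electron-rich benzylic carbinol.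

Step 6
Reactants: 9 (1R,2R)-2-{4-[(E)-3-(tert-butyldimethylsilyloxy)prop-1-enyl]-2,6-dimethoxyphenoxy}-1-(3,4,5-trimethoxyphenyl)propan-1-ol
Product: 10 (1R,2R)-2-{4-[(E)-3-hydroxyprop-1-enyl]-2,6-dimethoxyphenoxy}-1-(3,4,5-trimethoxyphenyl)propan-1-ol (CNP0196275.1)
Conditions: Bu4NF (1.2 equiv), THF, 0 °C → rt; H2O work-up
Reagents that add atoms: none
Why: Fluoride-induced desilylation driven by the strength of the Si–F bond; only the silyl ether reacts, and the mildly basic medium avoids ionisation of the benzylic C7 carbinol or of the cinnamyl alcohol, so both stereocentres and the E-alkene should be unchanged.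

## Compound list

1 | 4-bromo-2,6-dimethoxyphenol | COc1cc(Br)cc(OC)c1O | starting material
2 | (E)-tert-butyldimethyl{[3-(4,4,5,5-tetramethyl-1,3,2-dioxaborolan-2-yl)prop-2-en-1-yl]oxy}silane | CC(C)(C)[Si](C)(C)OC/C=C/B1OC(C)(C)C(C)(C)O1 | starting material
3 | 4-[(E)-3-(tert-butyldimethylsilyloxy)prop-1-enyl]-2,6-dimethoxyphenol | COc1cc(/C=C/CO[Si](C)(C)C(C)(C)C)cc(OC)c1O | intermediate
4 | ethyl (S)-lactate | C[C@H](O)C(=O)OCC | starting material
5 | ethyl (R)-2-{4-[(E)-3-(tert-butyldimethylsilyloxy)prop-1-enyl]-2,6-dimethoxyphenoxy}propanoate | CCOC(=O)[C@@H](C)Oc1c(OC)cc(/C=C/CO[Si](C)(C)C(C)(C)C)cc1OC | intermediate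
6 | 5-bromo-1,2,3-trimethoxybenzene | COc1cc(Br)cc(OC)c1OC | starting material
7 | 3,4,5-trimethoxyphenylmagnesium bromide | COc1cc([Mg]Br)cc(OC)c1OC | intermediate
8 | (R)-2-{4-[(E)-3-(tert-butyldimethylsilyloxy)prop-1-enyl]-2,6-dimethoxyphenoxy}propanal | O=C[C@@H](C)Oc1c(OC)cc(/C=C/CO[Si](C)(C)C(C)(C)C)cc1OC | intermediate
9 | (1R,2R)-2-{4-[(E)-3-(tert-butyldimethylsilyloxy)prop-1-enyl]-2,6-dimethoxyphenoxy}-1-(3,4,5-trimethoxyphenyl)propan-1-ol | COc1cc([C@@H](O)[C@@H](C)Oc2c(OC)cc(/C=C/CO[Si](C)(C)C(C)(C)C)cc2OC)cc(OC)c1OC | intermediate
10 | (1R,2R)-2-{4-[(E)-3-hydroxyprop-1-enyl]-2,6-dimethoxyphenoxy}-1-(3,4,5-trimethoxyphenyl)propan-1-ol | COc1cc([C@@H](O)[C@@H](C)Oc2c(OC)cc(/C=C/CO)cc2OC)cc(OC)c1OC | target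

## Step count and least certain steps

Total step count: 6. Longest linear sequence: 5 steps (steps 1, 2, 4, 5 and 6); step 3 is a one-step side branch.

**Step 5 (key step).** The most likely failure is insufficient chelation: the aryloxy oxygen binds magnesium weakly and THF competes for the metal, so the open transition state takes part and facial selectivity falls. Slow enolisation of 8 by the Grignard reagent would in addition erode C8. The fallback changes the way C7 is set. It sets out from the carbinol 9 as obtained from step 5, whatever its isomeric purity. Oxidation with Dess–Martin periodinane and NaHCO3 in CH2Cl2 should give (R)-2-{4-[(E)-3-(tert-butyldimethylsilyloxy)prop-1-enyl]-2,6-dimethoxyphenoxy}-1-(3,4,5-trimethoxyphenyl)propan-1-one F1. Reduction with the bulky, non-chelating hydride LiBH(s-Bu)3 in THF at −78 °C should then follow the polar Felkin–Anh model: the C8–O bond lies anti to the incoming hydride, which passes the C8 hydrogen, and this leads to the same threo carbinol. The fallback comes back to the route at 9.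

**Step 4.** The most likely failures are over-reduction, if the aluminium hemiacetal collapses before the quench, and partial epimerisation at C8 during work-up and concentration. The fallback sets out from 5 and separates reduction from aldehyde formation. LiBH4 in THF/MeOH at 0 °C should give (R)-2-{4-[(E)-3-(tert-butyldimethylsilyloxy)prop-1-enyl]-2,6-dimethoxyphenoxy}propan-1-ol F2, which is stable, can be purified and allows its enantiomeric purity to be checked. Oxidation with Dess–Martin periodinane and NaHCO3 in CH2Cl2 at 0 °C, followed by a cold filtration, returns to the route at 8.

**Step 1.** The most likely failure is slow oxidative addition into the very electron-rich phenoxide of 1, which leaves time for protodeboronation or homocoupling of 2. The fallback reverses the order of the two bond formations and sets out from 1. Mitsunobu reaction of 1 with 4 (PPh3, DIAD, THF) should give ethyl (R)-2-(4-bromo-2,6-dimethoxyphenoxy)propanoate F3, whose aryl bromide is an ether and no longer a phenoxide. Suzuki–Miyaura coupling of F3 with 2 under anhydrous fluoride activation (Pd(OAc)2, SPhos, CsF, dioxane, 80 °C), chosen to spare the ester and the C8 centre, comes back to the route at 5 and bypasses 3.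

**Step 2.** The most likely failure is a slow displacement by the doubly ortho-substituted phenol, so that alkylation of the reduced azodicarboxylate or elimination to the acrylate competes. The fallback replaces the redox condensation by a sulfonate displacement and sets out from 4. Tf2O and 2,6-lutidine in CH2Cl2 (−78 → 0 °C) should give ethyl (S)-2-(trifluoromethylsulfonyloxy)propanoate F4. F4 is then treated with 3 and K2CO3 in MeCN at −20 → 0 °C, an SN2 reaction with inversion at a temperature where the ester centre should not epimerise. The fallback comes back to the route at 5.

## Further compounds

F1 | step 5 | (R)-2-{4-[(E)-3-(tert-butyldimethylsilyloxy)prop-1-enyl]-2,6-dimethoxyphenoxy}-1-(3,4,5-trimethoxyphenyl)propan-1-one | COc1cc(C(=O)[C@@H](C)Oc2c(OC)cc(/C=C/CO[Si](C)(C)C(C)(C)C)cc2OC)cc(OC)c1OC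
F2 | step 4 | (R)-2-{4-[(E)-3-(tert-butyldimethylsilyloxy)prop-1-enyl]-2,6-dimethoxyphenoxy}propan-1-ol | OC[C@@H](C)Oc1c(OC)cc(/C=C/CO[Si](C)(C)C(C)(C)C)cc1OC
F3 | step 1 | ethyl (R)-2-(4-bromo-2,6-dimethoxyphenoxy)propanoate | CCOC(=O)[C@@H](C)Oc1c(OC)cc(Br)cc1OC
F4 | step 2 | ethyl (S)-2-(trifluoromethylsulfonyloxy)propanoate | C[C@H](OS(=O)(=O)C(F)(F)F)C(=O)OCC
A1 | alternative 1 | (S)-4-benzyl-3-[2-(4-bromo-2,6-dimethoxyphenoxy)acetyl]oxazolidin-2-one | O=C(COc1c(OC)cc(Br)cc1OC)N1[C@@H](Cc2ccccc2)COC1=O
A2 | alternative 1 | 3,4,5-trimethoxybenzaldehyde | COc1cc(C=O)cc(OC)c1OC
A3 | alternative 1 | (S)-4-benzyl-3-[(2S,3R)-2-(4-bromo-2,6-dimethoxyphenoxy)-3-hydroxy-3-(3,4,5-trimethoxyphenyl)propanoyl]oxazolidin-2-one | COc1cc([C@@H](O)[C@@H](C(=O)N2[C@@H](Cc3ccccc3)COC2=O)Oc2c(OC)cc(Br)cc2OC)cc(OC)c1OC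
A4 | alternative 2 | (1R,2R)-1-(methoxymethoxy)-1-(3,4,5-trimethoxyphenyl)propan-2-ol | COc1cc([C@@H](OCOC)[C@@H](C)O)cc(OC)c1OC
A5 | alternative 2 | 4-fluoro-3,5-dimethoxybenzaldehyde | COc1cc(C=O)cc(OC)c1F
A6 | alternative 2 | 4-{[(1R,2R)-1-(methoxymethoxy)-1-(3,4,5-trimethoxyphenyl)propan-2-yl]oxy}-3,5-dimethoxybenzaldehyde | COc1cc([C@@H](OCOC)[C@@H](C)Oc2c(OC)cc(C=O)cc2OC)cc(OC)c1OC
A7 | alternative 3 | (R)-2-(4-bromo-2,6-dimethoxyphenoxy)-1-(3,4,5-trimethoxyphenyl)prop-2-en-1-ol | COc1cc([C@@H](O)C(=C)Oc2c(OC)cc(Br)cc2OC)cc(OC)c1OC
A8 | alternative 3 | (1R,2R)-2-(4-bromo-2,6-dimethoxyphenoxy)-1-(3,4,5-trimethoxyphenyl)propan-1-ol | COc1cc([C@@H](O)[C@@H](C)Oc2c(OC)cc(Br)cc2OC)cc(OC)c1OC
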